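**Retrosynthetic overview**
1. The C3 isovalerate (acylation) and the C11–O aryl ether (Mitsunobu reaction with umbelliferone) are cut first, leaving a 3-silyloxy ent-albicanol.
2. C11 and C12 are traced back to a C9 ketone: α-methylenation at C8, sulfur-ylide epoxidation at C9, then Pd/formate hydrogenolysis, which sets C9.
3. Ring A is cut at C1–C10 and C4–C5: one iron-hydride radical–polar crossover annulation joins a C1–C4 enal-derived aldehyde to a 2-methylcyclohexenone. Ring B exists first (from (S)-carvone), ring A is formed second, and the coumarin is attached intact.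
4. Enabling feature: in ring A the gem-dimethyl quaternary C4 sits next to ring-fusion C5, and the methyl-bearing quaternary C10 lies between C1 and C9 of ring B. C4 is therefore a latent tertiary radical (isopropenyl + H•), C5=C10–C9=O a latent 2-methylcyclohexenone, and C1 a latent aldehyde.
5. Stereocontrol: C3 comes from a HYTRA acetate aldol; C5 and C10 come from a C7 acetoxy group (the carvone stereocentre) that is eliminated afterwards; the C1 hydroxyl left by the aldol is removed by dehydration and hydrogenation.

Key step: step 6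

Remark: locants C1–C12 are drimane numbers (C1–C10 decalin carbons, C11 the CH2O carbon on C9, C12 the exocyclic methylene carbon on C8). The C1 carbinol of the annulation product is assumed to be the axial epimer (anti to the C10 methyl); it is erased in steps 7 and 8.

Step 1
Reactants: 1 (R)-2-hydroxy-1,2,2-triphenylethyl acetate ((R)-HYTRA); 2 methacrolein
Product: 3 (R)-2-hydroxy-1,2,2-triphenylethyl (R)-3-hydroxy-4-methylpent-4-enoate
Conditions: LDA (2.1 equiv), THF, −78 → 0 °C; then 2, THF/2-methylbutane, −105 °C; aq NH4Cl
Reagents that add atoms: none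
Why: HYTRA acetate aldol, in which the dilithium enolate adds 1,2 to the enal and the triphenylglycol unit shields one enolate face, which should set C3 as R (the sense known for its additions to α-branched aldehydes), the minor diastereomer being removed by crystallisation.

Step 2
Reactants: 3 (R)-2-hydroxy-1,2,2-triphenylethyl (R)-3-hydroxy-4-methylpent-4-enoate
Product: 4 (R)-2-hydroxy-1,2,2-triphenylethyl (R)-3-[(tert-butyldimethylsilyl)oxy]-4-methylpent-4-enoate
Conditions: TBSCl, imidazole, DMF, rt
Reagents that add atoms: tert-butyldimethylsilyl chloride, CC(C)(C)[Si](C)(C)Cl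
Why: Imidazole-promoted silylation of the secondary allylic alcohol, the tertiary diphenylcarbinol of the auxiliary being too hindered to react.

Step 3
Reactants: 4 (R)-2-hydroxy-1,2,2-triphenylethyl (R)-3-[(tert-butyldimethylsilyl)oxy]-4-methylpent-4-enoate
Product: 5 (R)-3-[(tert-butyldimethylsilyl)oxy]-4-methylpent-4-enal
Conditions: DIBAL-H (2.2 equiv), CH2Cl2, −78 °C; Rochelle salt
Reagents that add atoms: none
Why: Partial ester reduction with DIBAL-H, in which the aluminium hemiacetal is stable at −78 °C and collapses to the aldehyde only on work-up, releasing the recoverable auxiliary diol without touching C3.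

Step 4
Reactants: 6 (S)-(+)-carvone
Product: 8 (S)-5-acetyl-2-methylcyclohex-2-en-1-one, via secondary ozonide 7 (not isolated)
Conditions: O3 (1 equiv), CH2Cl2, −78 °C; then Me2S, −78 °C → rt
Reagents that add atoms: ozone, [O-][O+]=O
Why: Ozonolysis, in which ozone attacks the electron-rich 1,1-disubstituted alkene far faster than the conjugated ring alkene, and neutral reductive work-up should give the methyl ketone without enolisation at the stereocentre.

Step 5
Reactants: 8 (S)-5-acetyl-2-methylcyclohex-2-en-1-one
Product: 9 (S)-5-acetoxy-2-methylcyclohex-2-en-1-one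
Conditions: mCPBA, NaHCO3, CH2Cl2, 0 °C → rt
Reagents that add atoms: meta-chloroperoxybenzoic acid, OOC(=O)c1cccc(Cl)c1
Why: Baeyer–Villiger oxidation, in which the secondary ring carbon migrates in preference to methyl and with retention, while the conjugated ketone and its electron-poor alkene react much more slowly under buffered conditions.

Step 6
Reactants: 5 (R)-3-[(tert-butyldimethylsilyl)oxy]-4-methylpent-4-enal; 9 (S)-5-acetoxy-2-methylcyclohex-2-en-1-one
Product: 12 ketol (drimane numbering) 7-acetoxy-1-hydroxy-3-(tert-butyldimethylsilyloxy)-4,4,10-trimethyl-trans-decalin-9-one, via tertiary C4 radical 10 (not isolated), via iron enolate 11 (not isolated)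
Conditions: Fe(acac)3 (30 mol%), PhSiH3 (2 equiv), EtOH (3 equiv), ClCH2CH2Cl, 0 °C → rt
Reagents that add atoms: none
Why: An iron hydride formed from Fe(acac)3 and PhSiH3 transfers H• to the 1,1-disubstituted alkene of 5 (Markovnikov) to give the tertiary C4 radical 10, which adds to the β-carbon C5 of enone 9; the resulting C10 α-keto radical is reduced by Fe(II) to the iron(III) enolate 11, which closes on the C1 aldehyde and is released by alcoholysis. The closest known reaction type is the metal-hydride HAT-initiated radical–polar crossover (Giese/aldol) annulation of γ,δ-unsaturated aldehydes with 2-alkylcycloalkenones, which builds 1-hydroxy-4,4,10-trimethyl-trans-decal-9-ones. Ring A is closed by an intermolecular radical conjugate addition (C4–C5) followed by a 6-(enolexo)-exo-trig aldol (C10–C1), ring B being preformed. C5 is set by addition anti to the C7 acetoxy group; C10 follows from C5 because the iron aldolate should form reversibly and the trans-fused chair, with both new ring bonds equatorial on ring B and the C3 silyloxy group equatorial, is the most stable; C1 should come out axial through chelated closure but is erased later. The step needs HAT to choose the isopropenyl group over the enone and the aldehyde, and aldol closure to outrun protonation of 11: the first follows from the preference of metal-hydride HAT for electron-rich alkenes, the second is helped by the small amount of alcohol and the six-membered transition state.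

Step 7
Reactants: 12 ketol 7-acetoxy-1-hydroxy-3-(tert-butyldimethylsilyloxy)-4,4,10-trimethyl-trans-decalin-9-one
Product: 14 dienone 3-(tert-butyldimethylsilyloxy)-4,4,10-trimethyl-trans-decala-1,7-dien-9-one, via Δ1-alkene acetate 13 (not isolated)
Conditions: Martin sulfurane (1.5 equiv), CH2Cl2, 0 °C → rt; then DBU (2 equiv), rt
Reagents that add atoms: none
Why: Martin sulfurane dehydration (anti elimination of the axial C1 alkoxysulfurane with axial H-2; C10 is quaternary, so only the Δ1 alkene can form) followed by E1cB loss of acetic acid from the β-acetoxy ketone with DBU, which erases the C7 control element.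

Step 8
Reactants: 14 dienone 3-(tert-butyldimethylsilyloxy)-4,4,10-trimethyl-trans-decala-1,7-dien-9-one
Product: 15 3-(tert-butyldimethylsilyloxy)-4,4,10-trimethyl-trans-decalin-9-one
Conditions: H2 (1 atm), 10% Pd/C, EtOAc, rt
Reagents that add atoms: none
Why: Catalytic hydrogenation saturates the C7=C8 enone bond and the isolated C1=C2 bond without creating a stereocentre, while the hindered C9 ketone and the silyl ether are not reduced.

Step 9
Reactants: 15 3-(tert-butyldimethylsilyloxy)-4,4,10-trimethyl-trans-decalin-9-one
Product: 16 3-(tert-butyldimethylsilyloxy)-4,4,10-trimethyl-8-methylidene-trans-decalin-9-one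
Conditions: (CH2O)n (3 equiv), i-Pr2NH·CF3CO2H (1 equiv), CF3CO2H (10 mol%), THF, reflux
Reagents that add atoms: paraformaldehyde (formaldehyde), C=O
Why: Ammonium-salt-mediated direct α-methylenation (Mannich condensation then elimination), regiochemically unambiguous because C8 is the only enolisable position next to the C9 ketone.

Step 10
Reactants: 16 3-(tert-butyldimethylsilyloxy)-4,4,10-trimethyl-8-methylidene-trans-decalin-9-one
Product: 17 spiro vinyl epoxide (C9–C11 oxirane; oxygen on the face of the C10 methyl; C8=C12 retained)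
Conditions: Me3S+ I−, n-BuLi, THF, −10 °C; then 16, −10 → 0 °C
Reagents that add atoms: trimethylsulfonium iodide, C[S+](C)C.[I-]
Why: Corey–Chaykovsky epoxidation, in which dimethylsulfonium methylide adds 1,2 and irreversibly to enones and should attack C9 axially from the face opposite the axial C10 methyl.

Step 11
Reactants: 17 spiro vinyl epoxide
Product: 18 3-O-TBS ent-albicanol-type alcohol (C9–H anti to the C10 methyl; C11 hydroxymethyl equatorial; C8=C12 exocyclic)
Conditions: Pd2(dba)3·CHCl3 (2.5 mol%), n-Bu3P (10 mol%), HCO2H, Et3N, dioxane, rt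
Reagents that add atoms: none
Why: Tsuji-type palladium-catalysed formate hydrogenolysis of a vinyl epoxide, in which Pd(0) ionises the allylic C9–O bond anti to oxygen and hydride is delivered to the more substituted terminus C9 from the palladium face (net inversion), which should place H-9 anti to the C10 methyl and keep the exocyclic alkene.

Step 12
Reactants: 18 3-O-TBS ent-albicanol-type alcohol; 19 umbelliferone (7-hydroxycoumarin)
Product: 20 7-O-(3-O-TBS-albicanyl) umbelliferone ether
Conditions: PPh3, DIAD, THF, 0 °C → rt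
Reagents that add atoms: none
Why: Mitsunobu etherification, in which the primary C11 alcohol is activated as its oxyphosphonium salt and displaced by the acidic phenol without involving a stereocentre.

Step 13
Reactants: 20 7-O-(3-O-TBS-albicanyl) umbelliferone ether
Product: 21 C3 alcohol (3-hydroxy-albicanyl umbelliferone ether)
Conditions: HF·pyridine, pyridine, THF, 0 °C → rt
Reagents that add atoms: none
Why: Fluoride-mediated desilylation under buffered conditions that should leave the aryl ether, the lactone and the exocyclic alkene untouched.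

Step 14
Reactants: 21 C3 alcohol (3-hydroxy-albicanyl umbelliferone ether)
Product: 22 target CNP0295317.1
Conditions: isovaleric anhydride, DMAP, pyridine, CH2Cl2, rt
Reagents that add atoms: isovaleric anhydride, CC(C)CC(=O)OC(=O)CC(C)C
Why: DMAP-catalysed acyl transfer to the equatorial C3 alcohol with retention of configuration gives the isovalerate.

**Compound list**
1 | (R)-2-hydroxy-1,2,2-triphenylethyl acetate, (R)-HYTRA | CC(=O)O[C@H](c1ccccc1)C(O)(c1ccccc1)c1ccccc1 | starting material
2 | methacrolein | CC(=C)C=O | starting material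
3 | (R)-2-hydroxy-1,2,2-triphenylethyl (R)-3-hydroxy-4-methylpent-4-enoate | C=C(C)[C@H](O)CC(=O)O[C@H](c1ccccc1)C(O)(c1ccccc1)c1ccccc1 | intermediate
4 | (R)-2-hydroxy-1,2,2-triphenylethyl (R)-3-[(tert-butyldimethylsilyl)oxy]-4-methylpent-4-enoate | C=C(C)[C@H](O[Si](C)(C)C(C)(C)C)CC(=O)O[C@H](c1ccccc1)C(O)(c1ccccc1)c1ccccc1 | intermediate
5 | (R)-3-[(tert-butyldimethylsilyl)oxy]-4-methylpent-4-enal | C=C(C)[C@H](O[Si](C)(C)C(C)(C)C)CC=O | intermediate
6 | (S)-(+)-carvone | O=C1C[C@@H](C(C)=C)CC=C1C | starting material
7 | secondary ozonide (1,2,4-trioxolane) of the isopropenyl group of 6 | O=C1C[C@@H](C2(C)OOCO2)CC=C1C | intermediate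
8 | (S)-5-acetyl-2-methylcyclohex-2-en-1-one | O=C1C[C@@H](C(C)=O)CC=C1C | intermediate
9 | (S)-5-acetoxy-2-methylcyclohex-2-en-1-one | O=C1C[C@@H](OC(C)=O)CC=C1C | intermediate
10 | tertiary C4 radical, (R)-3-(tert-butyldimethylsilyloxy)-2-methyl-5-oxopentan-2-yl | C[C](C)[C@H](O[Si](C)(C)C(C)(C)C)CC=O | intermediate
11 | iron(III) enolate (C9–O, C9=C10) of the C5 adduct, drawn as the enolate anion | [O-]C1C[C@@H](OC(C)=O)C[C@H](C(C)(C)[C@H](O[Si](C)(C)C(C)(C)C)CC=O)C=1C | intermediate
12 | ketol: 7-acetoxy-1-hydroxy-3-(tert-butyldimethylsilyloxy)-4,4,10-trimethyl-trans-decalin-9-one; C3, C5, C10 as in the target; 1-OH and 7-OAc axial on the face opposite the C10 methyl | O=C1C[C@@H](OC(C)=O)C[C@@H]2C(C)(C)[C@H](O[Si](C)(C)C(C)(C)C)C[C@@H](O)[C@@]12C | intermediate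
13 | Δ1-alkene acetate: 7-acetoxy-3-(tert-butyldimethylsilyloxy)-4,4,10-trimethyl-trans-decal-1-en-9-one | O=C1C[C@@H](OC(C)=O)C[C@@H]2C(C)(C)[C@H](O[Si](C)(C)C(C)(C)C)C=C[C@@]12C | intermediate
14 | dienone: 3-(tert-butyldimethylsilyloxy)-4,4,10-trimethyl-trans-decala-1,7-dien-9-one | O=C1C=CC[C@@H]2C(C)(C)[C@H](O[Si](C)(C)C(C)(C)C)C=C[C@@]12C | intermediate
15 | 3-(tert-butyldimethylsilyloxy)-4,4,10-trimethyl-trans-decalin-9-one | O=C1CCC[C@@H]2C(C)(C)[C@H](O[Si](C)(C)C(C)(C)C)CC[C@@]12C | intermediate
16 | 3-(tert-butyldimethylsilyloxy)-4,4,10-trimethyl-8-methylidene-trans-decalin-9-one | C=C1CC[C@@H]2C(C)(C)[C@H](O[Si](C)(C)C(C)(C)C)CC[C@@]2(C)C1=O | intermediate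
17 | spiro vinyl epoxide: C9–C11 oxirane with oxygen on the face of the C10 methyl, C8=C12 exocyclic | C=C1CC[C@@H]2C(C)(C)[C@H](O[Si](C)(C)C(C)(C)C)CC[C@@]2(C)[C@@]13CO3 | intermediate
18 | 3-O-TBS ent-albicanol-type alcohol: 11-hydroxy, C8=C12 exocyclic, H-9 anti to the C10 methyl | C=C1CC[C@@H]2C(C)(C)[C@H](O[Si](C)(C)C(C)(C)C)CC[C@@]2(C)[C@@H]1CO | intermediate
19 | umbelliferone (7-hydroxycoumarin) | Oc1ccc2ccc(=O)oc2c1 | starting material
20 | 7-O-(3-O-TBS-albicanyl) umbelliferone ether | C=C1CC[C@@H]2C(C)(C)[C@H](O[Si](C)(C)C(C)(C)C)CC[C@@]2(C)[C@@H]1COc1ccc2ccc(=O)oc2c1 | intermediate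
21 | C3 alcohol: 7-O-(3-hydroxy-albicanyl) umbelliferone ether | C=C1CC[C@@H]2C(C)(C)[C@H](O)CC[C@@]2(C)[C@@H]1COc1ccc2ccc(=O)oc2c1 | intermediate
22 | CNP0295317.1, (3R,5S,9R,10R)-configured (drimane numbering) 3-isovaleryloxy-albicanyl umbelliferone ether | C=C1CC[C@@H]2C(C)(C)[C@H](OC(=O)CC(C)C)CC[C@@]2(C)[C@@H]1COc1ccc2ccc(=O)oc2c1 | target

**Step count and risks**
Total: 14 steps. Longest linear sequence: 12 steps (steps 1–3, then 6–14); the carvone branch (steps 4–5) joins at step 6.

Most likely to fail:

1. Step 6. The tertiary radical may be reduced before it adds, the iron enolate may be protonated before it closes on the aldehyde, or the aldehyde may not survive the hydride conditions. The fallback sets out from 5 (with 9) and comes back at 12; it separates the two bond formations. Acetalisation of 5 (HC(OMe)3, MeOH, PPTS) should give tert-butyl{[(3R)-1,1-dimethoxy-4-methylpent-4-en-3-yl]oxy}dimethylsilane F1. Reductive olefin–enone coupling of F1 with 9 (Fe(acac)3, PhSiH3, EtOH/ethylene glycol, where protonation of the enolate is now wanted) should give the trans-3,5-disubstituted 2-methylcyclohexanone acetal F2, its C10 epimers being of no consequence. Mild hydrolysis (PPTS, wet acetone) should give the keto-aldehyde F3. A separate, reversible acid-catalysed intramolecular aldol through the more substituted enol (TsOH, benzene, rt) should then close ring A to 12.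

2. Step 7. The activated C1–O bond next to the quaternary C10 may ionise with a 1,2-shift, or the β-hydroxy ketone may open by retro-aldol instead of undergoing anti elimination. The fallback sets out from 12 and comes back at 15; it removes the C1 oxygen by radical deoxygenation. Thiocarbonylation (1,1'-thiocarbonyldiimidazole, DMAP, toluene, 80 °C) should give the C1 O-imidazolylthiocarbonate F4. Barton–McCombie reduction (Bu3SnH at high concentration to outrun a 1,2-acyl shift, AIBN, toluene, 90 °C) should give the 1-deoxy acetoxy ketone F5. DBU should eliminate acetic acid to the C7=C8 enone F6, and hydrogenation (H2, Pd/C, EtOAc) returns 15.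

3. Step 10. The ylide may add in conjugate fashion at the unhindered C12 terminus (cyclopropane formation), or attack at the hindered C9 carbonyl may be slow or on the wrong face. The fallback sets out from 15 and comes back at 20; it brings in C11 by olefination, the C11–O bond by conjugate addition and C12 last. Wittig methylenation of 15 (Ph3P=CH2, toluene, 90 °C) should give the 9-methylidene compound F7. Allylic oxidation at C8, the only allylic CH2 (cat. SeO2, t-BuOOH, CH2Cl2), should give allylic alcohol F8, and Dess–Martin oxidation the 8-keto-9(11)-ene F9. Oxa-Michael addition of 19 (cat. DBU, MeCN) with thermodynamic protonation at C9 should give the β-aryloxy ketone F10 with the CH2OAr group equatorial. Non-basic Lombardo–Takai methylenation of the C8 ketone (Zn, CH2Br2, TiCl4) returns 20.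

**Further compounds**
F1 | step 6 | tert-butyl{[(3R)-1,1-dimethoxy-4-methylpent-4-en-3-yl]oxy}dimethylsilane | C=C(C)[C@H](O[Si](C)(C)C(C)(C)C)CC(OC)OC
F2 | step 6 | (5S)-5-acetoxy-3-[(3R)-3-(tert-butyldimethylsilyloxy)-5,5-dimethoxy-2-methylpentan-2-yl]-2-methylcyclohexanone, 3,5-trans, C2 epimers | O=C1C[C@@H](OC(C)=O)C[C@H](C(C)(C)[C@H](O[Si](C)(C)C(C)(C)C)CC(OC)OC)C1C
F3 | step 6 | keto-aldehyde: (3R)-4-[(5S)-5-acetoxy-2-methyl-3-oxocyclohexyl]-3-(tert-butyldimethylsilyloxy)-4-methylpentanal, 3,5-trans on the ring | O=C1C[C@@H](OC(C)=O)C[C@H](C(C)(C)[C@H](O[Si](C)(C)C(C)(C)C)CC=O)C1C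
F4 | step 7 | C1 O-(imidazol-1-ylthiocarbonyl) derivative of ketol 12 | O=C1C[C@@H](OC(C)=O)C[C@@H]2C(C)(C)[C@H](O[Si](C)(C)C(C)(C)C)C[C@@H](OC(=S)n3ccnc3)[C@@]12C
F5 | step 7 | 7-acetoxy-3-(tert-butyldimethylsilyloxy)-4,4,10-trimethyl-trans-decalin-9-one | O=C1C[C@@H](OC(C)=O)C[C@@H]2C(C)(C)[C@H](O[Si](C)(C)C(C)(C)C)CC[C@@]12C
F6 | step 7 | 3-(tert-butyldimethylsilyloxy)-4,4,10-trimethyl-trans-decal-7-en-9-one | O=C1C=CC[C@@H]2C(C)(C)[C@H](O[Si](C)(C)C(C)(C)C)CC[C@@]12C
F7 | step 10 | 3-(tert-butyldimethylsilyloxy)-4,4,10-trimethyl-9-methylidene-trans-decalin | C=C1CCC[C@@H]2C(C)(C)[C@H](O[Si](C)(C)C(C)(C)C)CC[C@@]12C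
F8 | step 10 | 3-(tert-butyldimethylsilyloxy)-4,4,10-trimethyl-9-methylidene-trans-decalin-8-ol, C8 configuration open | C=C1C(O)CC[C@@H]2C(C)(C)[C@H](O[Si](C)(C)C(C)(C)C)CC[C@@]12C
F9 | step 10 | 3-(tert-butyldimethylsilyloxy)-4,4,10-trimethyl-9-methylidene-trans-decalin-8-one | C=C1C(=O)CC[C@@H]2C(C)(C)[C@H](O[Si](C)(C)C(C)(C)C)CC[C@@]2(C)1
F10 | step 10 | 9-[(2-oxo-2H-chromen-7-yl)oxymethyl]-3-(tert-butyldimethylsilyloxy)-4,4,10-trimethyl-trans-decalin-8-one, CH2OAr equatorial | O=C1CC[C@@H]2C(C)(C)[C@H](O[Si](C)(C)C(C)(C)C)CC[C@@]2(C)[C@@H]1COc1ccc2ccc(=O)oc2c1
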